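**Retrosynthetic overview**

1. Target 13 ← global desilylation of penta-silyl ether 12 (upper flavan-3-ol unit: rings A, C, B, atoms marked u; lower flavan-3,4-diol unit: resorcinol ring D, pyran ring F, catechol ring E, atoms marked l).
2. Ring F of 12 ← one-flask union of phenol 10 with epoxy aldehyde 5: C4a(l)–C4(l) by phenoxide-directed ortho-hydroxyalkylation, then O1(l)–C2(l) by 6-endo epoxide opening.
3. Enabling feature: ring D is a resorcinol in which C4a(l) is ortho to O1(l) and para to O7(l), and C2(l) is benzylic and para to the 4'-oxygen of ring E; the same phenol oxygen therefore first directs the C–C bond and then closes the pyran ring at the activated epoxide carbon.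
4. 10 ← C4(u)–C6(l) Friedel–Crafts bond between resorcinol 9 and flavan-3,4-diol 8; ring C of 8 ← the same annulation of phenol 6 with 5.
5. 5 ← ethyl caffeate 1 by Sharpless epoxidation, the source of C2 and C3 of both units; ring order: C first, F last.

Key step: step 7

Remark: 3-(tert-butyldimethylsilyloxy)phenol 6 is taken as a catalogue compound, and the titanium-bound intermediates 7 and 11 are written as the free alcohols (TBS = tert-butyldimethylsilyl).

**Step 1**
Reactants: 1 ethyl caffeate, ethyl (E)-3-(3,4-dihydroxyphenyl)prop-2-enoate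
Product: 2 ethyl (E)-3-[3,4-bis(tert-butyldimethylsilyloxy)phenyl]prop-2-enoate
Conditions: TBSCl (2.4 equiv), imidazole (5 equiv), DMF, rt
Reagents that add atoms: tert-butyldimethylsilyl chloride (TBSCl), CC(C)(C)[Si](C)(C)Cl
Why: Imidazole-promoted silylation of both catechol hydroxyls; silyl ethers are chosen because fluoride removes them at the end without hydrogenolysis or acid, which the benzylic C4(l) hydroxyl would not tolerate.

**Step 2**
Reactants: 2 ethyl (E)-3-[3,4-bis(tert-butyldimethylsilyloxy)phenyl]prop-2-enoate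
Product: 3 (E)-3-[3,4-bis(tert-butyldimethylsilyloxy)phenyl]prop-2-en-1-ol
Conditions: i-Bu2AlH (2.5 equiv), CH2Cl2, −78 °C
Reagents that add atoms: none
Why: 1,2-Reduction of the conjugated ester by the aluminium hydride should give the E allylic alcohol and leave the aryl silyl ethers and the alkene untouched.

**Step 3**
Reactants: 3 (E)-3-[3,4-bis(tert-butyldimethylsilyloxy)phenyl]prop-2-en-1-ol
Product: 4 [(2S,3S)-3-[3,4-bis(tert-butyldimethylsilyloxy)phenyl]oxiran-2-yl]methanol (trans)
Conditions: Ti(OiPr)4 (10 mol%), L-(+)-diethyl tartrate (12 mol%), t-BuOOH, 4 Å MS, CH2Cl2, −20 °C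
Reagents that add atoms: tert-butyl hydroperoxide, CC(C)(C)OO
Why: Sharpless asymmetric epoxidation; the L-(+)-tartrate should deliver oxygen to the alkene face that gives the (2S,3S)-trans-epoxide, as with (E)-cinnamyl alcohol, which fixes the carbons that become C2 and C3 of both flavan units.

**Step 4**
Reactants: 4 [(2S,3S)-3-[3,4-bis(tert-butyldimethylsilyloxy)phenyl]oxiran-2-yl]methanol
Product: 5 (2R,3S)-3-[3,4-bis(tert-butyldimethylsilyloxy)phenyl]oxirane-2-carbaldehyde (trans)
Conditions: SO3·pyridine, DMSO, Et3N, CH2Cl2, 0 °C; used crude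
Reagents that add atoms: none
Why: Parikh–Doering oxidation is base-buffered, so the acid-labile benzylic epoxide should survive, and the alpha stereocentre, held in the oxirane, should not epimerise (the descriptor changes from S to R only through the priority of the formyl group).

**Step 5**
Reactants: 6 3-(tert-butyldimethylsilyloxy)phenol; 5 (2R,3S)-3-[3,4-bis(tert-butyldimethylsilyloxy)phenyl]oxirane-2-carbaldehyde
Product: 8 (2R,3S,4S)-7-(tert-butyldimethylsilyloxy)-2-[3,4-bis(tert-butyldimethylsilyloxy)phenyl]chromane-3,4-diol (2,3-trans-3,4-cis), via anti epoxy alcohol 7 (not isolated)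
Conditions: 6, Ti(OiPr)4 (1.1 equiv), toluene, rt, then evaporation; 5, CH2Cl2, 0 °C to rt, then 40 °C
Reagents that add atoms: none
Why: Proposed new method: the aryloxytitanium triisopropoxide of 6 should add through its unhindered ortho carbon (para to the silyloxy group) to the titanium-coordinated aldehyde within a six-membered chelate, as in the ortho-specific hydroxyalkylation of metal phenoxides with alpha-oxygenated aldehydes, and the same phenoxide oxygen should then open the titanium-bound epoxy alcohol 7 in the 6-endo mode at the benzylic carbon with inversion, as in the Ti(OiPr)4-mediated C3-selective opening of 2,3-epoxy alcohols, which sets the 2,3-trans relation (2R); the C4 configuration is not critical here because C4 is ionised in step 6.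

**Step 6**
Reactants: 8 (2R,3S,4S)-7-(tert-butyldimethylsilyloxy)-2-[3,4-bis(tert-butyldimethylsilyloxy)phenyl]chromane-3,4-diol; 9 resorcinol
Product: 10 (2R,3S,4R)-7-(tert-butyldimethylsilyloxy)-2-[3,4-bis(tert-butyldimethylsilyloxy)phenyl]-4-(2,4-dihydroxyphenyl)chroman-3-ol (2,3-trans-3,4-trans)
Conditions: 9 (10 equiv), BF3·OEt2 (0.3 equiv), Et2O–CH2Cl2, 0 °C
Reagents that add atoms: none
Why: SN1 Friedel–Crafts alkylation, in which the Lewis acid ionises the C4 hydroxyl to a benzylic cation stabilised by the ortho ring oxygen and the para C7 silyloxy group and excess resorcinol attacks through its C4 anti to the C3 hydroxyl, which should set the 3,4-trans (4R) centre as in the classical condensations of flavan-3,4-diols with resorcinol.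

**Step 7**
Reactants: 10 (2R,3S,4R)-7-(tert-butyldimethylsilyloxy)-2-[3,4-bis(tert-butyldimethylsilyloxy)phenyl]-4-(2,4-dihydroxyphenyl)chroman-3-ol; 5 (2R,3S)-3-[3,4-bis(tert-butyldimethylsilyloxy)phenyl]oxirane-2-carbaldehyde
Product: 12 (2R,3S,4S)-2-[3,4-bis(tert-butyldimethylsilyloxy)phenyl]-6-[(2R,3S,4R)-7-(tert-butyldimethylsilyloxy)-2-[3,4-bis(tert-butyldimethylsilyloxy)phenyl]-3-hydroxychroman-4-yl]chromane-3,4,7-triol, via anti epoxy alcohol 11 (not isolated)
Conditions: 10, Ti(OiPr)4 (3.3 equiv), toluene, rt, then evaporation; 5 (1.3 equiv), CH2Cl2, 0 °C to rt, then 40 °C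
Reagents that add atoms: none
Why: Proposed new method: the titanium aryloxide of 10 should deliver the resorcinol carbon para to its hindered hydroxyl (the future C4a(l)) to the titanium-coordinated aldehyde of 5 through a six-membered chelate, and the titanium-bound epoxy alcohol 11 so formed is then opened at its benzylic carbon by the same phenoxide oxygen, which makes the O1(l)–C2(l) bond. The closest known reaction types are the ortho-specific hydroxyalkylation of magnesium and titanium phenoxides with alpha-oxygenated aldehydes, the Ti(OiPr)4-mediated C3-selective opening of 2,3-epoxy alcohols and the 6-endo cyclisation of 2'-hydroxychalcone epoxides to 2,3-trans-dihydroflavonols. Ring F closes in the 6-endo-tet mode, preferred over 5-exo because the attacked carbon is benzylic and para to a silyloxy group of ring E and because titanium bridges the C4(l) alkoxide and the epoxide oxygen. C2(l) is set by inversion at the (3S)-epoxide carbon (trans-epoxide to 2,3-trans, 2R), C3(l) is carried over from 5, and C4(l) is set by Felkin–Anh attack anti to the epoxide C–O bond of the non-chelated aldehyde, which gives the anti epoxy alcohol and hence the 3,4-cis diol (4S). The step needs site selectivity on ring D, secured because the competing ortho carbon lies between two oxygen substituents and only the para-disposed oxygen is ortho to the attacked carbon, and facial selectivity at the aldehyde, secured by the adjacent epoxide stereocentre; the remote upper unit plays no part.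

**Step 8**
Reactants: 12 (2R,3S,4S)-2-[3,4-bis(tert-butyldimethylsilyloxy)phenyl]-6-[(2R,3S,4R)-7-(tert-butyldimethylsilyloxy)-2-[3,4-bis(tert-butyldimethylsilyloxy)phenyl]-3-hydroxychroman-4-yl]chromane-3,4,7-triol
Product: 13 (2R,3S,4S)-2-(3,4-dihydroxyphenyl)-6-[(2R,3S,4R)-2-(3,4-dihydroxyphenyl)-3,7-dihydroxychroman-4-yl]chromane-3,4,7-triol (target)
Conditions: n-Bu4NF (6 equiv), AcOH (6 equiv), THF, 0 °C to rt, under argon; Sephadex LH-20
Reagents that add atoms: none
Why: Fluoride cleavage of the five aryl silyl ethers, buffered with acetic acid so that the freed phenoxides should not trigger quinone methide ring opening, C2 epimerisation or loss of the C4(l) hydroxyl; no stereocentre is touched.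

**Compound list**

1 | ethyl caffeate, ethyl (E)-3-(3,4-dihydroxyphenyl)prop-2-enoate | CCOC(=O)/C=C/c1ccc(O)c(O)c1 | starting material
2 | ethyl (E)-3-[3,4-bis(tert-butyldimethylsilyloxy)phenyl]prop-2-enoate | CCOC(=O)/C=C/c1ccc(O[Si](C)(C)C(C)(C)C)c(O[Si](C)(C)C(C)(C)C)c1 | intermediate
3 | (E)-3-[3,4-bis(tert-butyldimethylsilyloxy)phenyl]prop-2-en-1-ol | OC/C=C/c1ccc(O[Si](C)(C)C(C)(C)C)c(O[Si](C)(C)C(C)(C)C)c1 | intermediate
4 | [(2S,3S)-3-[3,4-bis(tert-butyldimethylsilyloxy)phenyl]oxiran-2-yl]methanol | OC[C@@H]1O[C@H]1c1ccc(O[Si](C)(C)C(C)(C)C)c(O[Si](C)(C)C(C)(C)C)c1 | intermediate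
5 | (2R,3S)-3-[3,4-bis(tert-butyldimethylsilyloxy)phenyl]oxirane-2-carbaldehyde | O=C[C@@H]1O[C@H]1c1ccc(O[Si](C)(C)C(C)(C)C)c(O[Si](C)(C)C(C)(C)C)c1 | intermediate
6 | 3-(tert-butyldimethylsilyloxy)phenol | CC(C)(C)[Si](C)(C)Oc1cccc(O)c1 | starting material
7 | (S)-[(2S,3S)-3-[3,4-bis(tert-butyldimethylsilyloxy)phenyl]oxiran-2-yl][2-hydroxy-4-(tert-butyldimethylsilyloxy)phenyl]methanol (anti epoxy alcohol) | O[C@@H](c1ccc(O[Si](C)(C)C(C)(C)C)cc1O)[C@@H]1O[C@H]1c1ccc(O[Si](C)(C)C(C)(C)C)c(O[Si](C)(C)C(C)(C)C)c1 | intermediate (not isolated)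
8 | (2R,3S,4S)-7-(tert-butyldimethylsilyloxy)-2-[3,4-bis(tert-butyldimethylsilyloxy)phenyl]chromane-3,4-diol | CC(C)(C)[Si](C)(C)Oc1ccc2c(c1)O[C@H](c1ccc(O[Si](C)(C)C(C)(C)C)c(O[Si](C)(C)C(C)(C)C)c1)[C@@H](O)[C@H]2O | intermediate
9 | resorcinol | Oc1cccc(O)c1 | starting material
10 | (2R,3S,4R)-7-(tert-butyldimethylsilyloxy)-2-[3,4-bis(tert-butyldimethylsilyloxy)phenyl]-4-(2,4-dihydroxyphenyl)chroman-3-ol | CC(C)(C)[Si](C)(C)Oc1ccc2c(c1)O[C@H](c1ccc(O[Si](C)(C)C(C)(C)C)c(O[Si](C)(C)C(C)(C)C)c1)[C@@H](O)[C@@H]2c1ccc(O)cc1O | intermediate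
11 | (2R,3S,4R)-7-(tert-butyldimethylsilyloxy)-2-[3,4-bis(tert-butyldimethylsilyloxy)phenyl]-4-[2,4-dihydroxy-5-[(S)-hydroxy[(2S,3S)-3-[3,4-bis(tert-butyldimethylsilyloxy)phenyl]oxiran-2-yl]methyl]phenyl]chroman-3-ol (anti epoxy alcohol) | CC(C)(C)[Si](C)(C)Oc1ccc2c(c1)O[C@H](c1ccc(O[Si](C)(C)C(C)(C)C)c(O[Si](C)(C)C(C)(C)C)c1)[C@@H](O)[C@@H]2c1cc([C@H](O)[C@@H]2O[C@H]2c2ccc(O[Si](C)(C)C(C)(C)C)c(O[Si](C)(C)C(C)(C)C)c2)c(O)cc1O | intermediate (not isolated)
12 | (2R,3S,4S)-2-[3,4-bis(tert-butyldimethylsilyloxy)phenyl]-6-[(2R,3S,4R)-7-(tert-butyldimethylsilyloxy)-2-[3,4-bis(tert-butyldimethylsilyloxy)phenyl]-3-hydroxychroman-4-yl]chromane-3,4,7-triol | CC(C)(C)[Si](C)(C)Oc1ccc2c(c1)O[C@H](c1ccc(O[Si](C)(C)C(C)(C)C)c(O[Si](C)(C)C(C)(C)C)c1)[C@@H](O)[C@@H]2c1cc2c(cc1O)O[C@H](c1ccc(O[Si](C)(C)C(C)(C)C)c(O[Si](C)(C)C(C)(C)C)c1)[C@@H](O)[C@H]2O | intermediate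
13 | (2R,3S,4S)-2-(3,4-dihydroxyphenyl)-6-[(2R,3S,4R)-2-(3,4-dihydroxyphenyl)-3,7-dihydroxychroman-4-yl]chromane-3,4,7-triol | Oc1ccc2c(c1)O[C@H](c1ccc(O)c(O)c1)[C@@H](O)[C@@H]2c1cc2c(cc1O)O[C@H](c1ccc(O)c(O)c1)[C@@H](O)[C@H]2O | target

**Step count**

Total step count: 8. Longest linear sequence: 8 steps (1 to 13; aldehyde 5 enters twice, in steps 5 and 7).

**Steps most likely to fail**

1. Step 7 (Proposed new method). What may go wrong: hydroxyalkylation at the ortho carbon between the two ring D oxygens, low facial discrimination at the aldehyde, or titanium-induced breakdown of 5 before the C–C bond forms. The fallback uses a prefunctionalised arene and known chemistry in place of phenoxide-directed C–H functionalisation. It sets out from 10, which is iodinated with N-iodosuccinimide (MeCN, −20 °C) at the resorcinol carbon para to the hindered hydroxyl to give (2R,3S,4R)-7-(tert-butyldimethylsilyloxy)-2-[3,4-bis(tert-butyldimethylsilyloxy)phenyl]-4-(2,4-dihydroxy-5-iodophenyl)chroman-3-ol F1. The three hydroxyls are magnesiated with MeMgCl, and iodine–magnesium exchange with i-PrMgCl·LiCl (THF, −20 °C) gives the aryl Grignard reagent. Its addition to 5 at −78 °C (Felkin–Anh addition of an organomagnesium reagent to a 2,3-epoxy aldehyde) should give epoxy alcohol 11, here isolated. Catalytic camphorsulfonic acid in CH2Cl2 at 0 °C then closes ring F by 6-endo phenol opening of the aryl epoxide, and the route is rejoined at 12.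

2. Step 5 (Proposed new method). What may go wrong: slow C–C bond formation by the titanium aryloxide, with competing ionisation of the hydroxybenzyl alkoxide to an ortho-quinone methide and oligomerisation. The fallback sets out from 6, which is iodinated ortho to the hydroxyl and para to the silyloxy group (N-iodosuccinimide, MeCN, 0 °C) to give 2-iodo-5-(tert-butyldimethylsilyloxy)phenol F2. Deprotonation with MeMgCl, iodine–magnesium exchange with i-PrMgCl·LiCl and addition to 5 at −78 °C should give epoxy alcohol 7, here isolated. Catalytic camphorsulfonic acid in CH2Cl2 closes ring C, and the route is rejoined at 8.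

3. Step 3. What may go wrong: titanium-promoted solvolytic opening of the electron-rich benzylic epoxide by isopropanol or tartrate during the epoxidation and on work-up. The fallback sets out from 3, which is oxidised with MnO2 in CH2Cl2 to (E)-3-[3,4-bis(tert-butyldimethylsilyloxy)phenyl]prop-2-enal F3. Iminium-catalysed asymmetric epoxidation of this enal with aqueous H2O2 and 10 mol% of (R)-2-[bis(3,5-bis(trifluoromethyl)phenyl)(trimethylsilyloxy)methyl]pyrrolidine (CH2Cl2, rt), the catalyst enantiomer expected to deliver the (2R,3S)-epoxide, should give the aldehyde directly. Epoxy alcohol 4 and step 4 are bypassed, and the route is rejoined at 5.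

**Further compounds**

F1 | step 7 | (2R,3S,4R)-7-(tert-butyldimethylsilyloxy)-2-[3,4-bis(tert-butyldimethylsilyloxy)phenyl]-4-(2,4-dihydroxy-5-iodophenyl)chroman-3-ol | CC(C)(C)[Si](C)(C)Oc1ccc2c(c1)O[C@H](c1ccc(O[Si](C)(C)C(C)(C)C)c(O[Si](C)(C)C(C)(C)C)c1)[C@@H](O)[C@@H]2c1cc(I)c(O)cc1O
F2 | step 5 | 2-iodo-5-(tert-butyldimethylsilyloxy)phenol | CC(C)(C)[Si](C)(C)Oc1ccc(I)c(O)c1
F3 | step 3 | (E)-3-[3,4-bis(tert-butyldimethylsilyloxy)phenyl]prop-2-enal | O=C/C=C/c1ccc(O[Si](C)(C)C(C)(C)C)c(O[Si](C)(C)C(C)(C)C)c1
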